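**Retrosynthetic overview**

1. Target 25 comes from one hydrogenolysis of the fully O-benzylated ester 24.
2. 24 comes from a ring-expanding esterification of the cis-dihydrobenzofuran-3-ylmethanol 15 with acid 21: ring A shifts from C3 to the CH2 carbon through a phenonium ion, the furan ring becomes pyran ring C, and the carboxylate takes C3.
3. 15 comes from exo opening of the epoxide in 13 by an aryllithium; 13 is the Mitsunobu ether of bromophenol 12 and epoxy alcohol 7.
4. 7 comes from catechol and acrolein (Sharpless kinetic resolution); 12 from resorcinol (C–H borylation/oxidation, bromination); 21 from 4-bromophenol (iodination, methylation, C–O coupling, CO2).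
5. Ring order: rings A and B are carried in as arenes; the five-membered O-ring is closed in step 9 and enlarged to ring C in step 14.

Assumption: benzyl bromide, 4-methylbenzyl bromide, iodomethane, benzyl alcohol and CO2 are treated as reagents; racemic 6 is resolved, so step 4 can deliver at most half of it as 7.

**Route**

Step 1
Reactants: 1 catechol
Product: 2 1,2-bis(benzyloxy)benzene
Conditions: BnBr, K2CO3, DMF, 60 °C
Reagents that add atoms: benzyl bromide, BrCc1ccccc1
Why: Williamson etherification of both phenols; no stereocenter is involved.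

Step 2
Reactants: 2 1,2-bis(benzyloxy)benzene
Product: 3 4-bromo-1,2-bis(benzyloxy)benzene
Conditions: NBS, MeCN, 0 to 25 °C
Reagents that add atoms: N-bromosuccinimide, O=C1CCC(=O)N1Br
Why: Electrophilic aromatic bromination goes para to one alkoxy group (position 4), the usual outcome for 1,2-dialkoxybenzenes.

Step 3
Reactants: 3 4-bromo-1,2-bis(benzyloxy)benzene; 4 acrolein
Product: 6 rac-1-[3,4-bis(benzyloxy)phenyl]prop-2-en-1-ol, via aryllithium 5 (not isolated)
Conditions: n-BuLi, THF, −78 °C; then 4, −78 °C; then H2O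
Reagents that add atoms: none
Why: Bromine–lithium exchange followed by 1,2-addition of the hard aryllithium to the aldehyde gives the racemic allylic alcohol.

Step 4
Reactants: 6 rac-1-[3,4-bis(benzyloxy)phenyl]prop-2-en-1-ol
Product: 7 (S)-[3,4-bis(benzyloxy)phenyl][(2R)-oxiran-2-yl]methanol
Conditions: Ti(OiPr)4 (10 mol %), L-(+)-diisopropyl tartrate (15 mol %), t-BuOOH (0.55 equiv), 4 Å molecular sieves, CH2Cl2, −20 °C
Reagents that add atoms: tert-butyl hydroperoxide, CC(C)(C)OO
Why: Sharpless asymmetric epoxidation run as a kinetic resolution: with the L-tartrate the (R)-alcohol is epoxidised fast and on the face that gives the erythro (1S,2R) epoxy alcohol, which sets both stereocenters of the C3 unit, while the (S)-alcohol stays behind unchanged.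

Step 5
Reactants: 8 resorcinol
Product: 9 1,3-bis[(4-methylbenzyl)oxy]benzene
Conditions: 4-methylbenzyl bromide, K2CO3, DMF, 60 °C
Reagents that add atoms: 4-methylbenzyl bromide, Cc1ccc(CBr)cc1
Why: Williamson etherification; the 4-methylbenzyl group is chosen because every C–H of its ring has an ortho substituent (inert in step 6) and it leaves by hydrogenolysis in step 15.

Step 6
Reactants: 9 1,3-bis[(4-methylbenzyl)oxy]benzene
Product: 11 3,5-bis[(4-methylbenzyl)oxy]phenol, via arylboronate 10 (not isolated)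
Conditions: [Ir(OMe)(cod)]2 (1 mol %), 4,4'-di-tert-butyl-2,2'-bipyridine (2 mol %), B2pin2 (0.6 equiv), THF, 60 °C; then KHSO5 (as 2KHSO5·KHSO4·K2SO4), acetone/H2O, 25 °C
Reagents that add atoms: potassium peroxymonosulfate, [K+].[O-]S(=O)(=O)OO
Why: Sterically controlled iridium-catalysed C–H borylation takes the only C–H that has no ortho substituent (C5 of the resorcinol ring), and peroxymonosulfate oxidises the C–B bond to C–OH in the same flask (one-pot borylation/oxidation).

Step 7
Reactants: 11 3,5-bis[(4-methylbenzyl)oxy]phenol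
Product: 12 2-bromo-3,5-bis[(4-methylbenzyl)oxy]phenol
Conditions: NBS (1.0 equiv), i-Pr2NH (10 mol %), CH2Cl2, −78 to 0 °C
Reagents that add atoms: N-bromosuccinimide, O=C1CCC(=O)N1Br
Why: Amine-catalysed ortho-bromination of phenols: the N-bromoamine hydrogen-bonded to the OH delivers bromine to the ortho carbon, and the para carbon is shielded by two benzyloxy groups.

Step 8
Reactants: 12 2-bromo-3,5-bis[(4-methylbenzyl)oxy]phenol; 7 (S)-[3,4-bis(benzyloxy)phenyl][(2R)-oxiran-2-yl]methanol
Product: 13 (2R)-2-[(R)-[3,4-bis(benzyloxy)phenyl]{2-bromo-3,5-bis[(4-methylbenzyl)oxy]phenoxy}methyl]oxirane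
Conditions: PPh3, DIAD, THF, 0 to 25 °C
Reagents that add atoms: none
Why: Mitsunobu etherification: the phenoxide displaces the oxyphosphonium group by SN2 with inversion at the benzylic carbinol (the neighbouring epoxide disfavours ionisation), so the (1S)-alcohol gives the (R)-ether, the future C2, with the epoxide untouched.

Step 9
Reactants: 13 (2R)-2-[(R)-[3,4-bis(benzyloxy)phenyl]{2-bromo-3,5-bis[(4-methylbenzyl)oxy]phenoxy}methyl]oxirane
Product: 15 [(2S,3S)-2-[3,4-bis(benzyloxy)phenyl]-4,6-bis[(4-methylbenzyl)oxy]-2,3-dihydro-1-benzofuran-3-yl]methanol, via aryllithium 14 (not isolated)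
Conditions: t-BuLi (2.1 equiv), THF, −78 to −40 °C; then H2O
Reagents that add atoms: none
Why: Parham-type cyclisation: bromine–lithium exchange, then intramolecular exo opening of the epoxide (the mode preferred by o-lithioaryl glycidyl ethers without Lewis acid) at its internal carbon with inversion, which sets C3 and places CH2OH cis to the aryl group while C2 is untouched.

Step 10
Reactants: 16 4-bromophenol
Product: 17 4-bromo-2,6-diiodophenol
Conditions: I2 (1.05 equiv), 30% H2O2, H2O, 50 °C
Reagents that add atoms: iodine, II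
Why: Electrophilic iodination of both ortho positions of the phenol (para is blocked by bromine), with H2O2 re-oxidising iodide so that both iodine atoms are used.

Step 11
Reactants: 17 4-bromo-2,6-diiodophenol
Product: 18 5-bromo-1,3-diiodo-2-methoxybenzene
Conditions: MeI, K2CO3, acetone, 56 °C
Reagents that add atoms: iodomethane, CI
Why: Williamson O-methylation installs the 4-O-methyl group of the gallate.

Step 12
Reactants: 18 5-bromo-1,3-diiodo-2-methoxybenzene
Product: 19 1,3-bis(benzyloxy)-5-bromo-2-methoxybenzene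
Conditions: BnOH, CuI (20 mol %), 3,4,7,8-tetramethyl-1,10-phenanthroline (40 mol %), Cs2CO3, toluene, 110 °C
Reagents that add atoms: benzyl alcohol, OCc1ccccc1
Why: Copper-catalysed Ullmann-type C–O coupling of aryl iodides with an aliphatic alcohol; C–I reacts much faster than C–Br, so the bromide is kept for step 13.

Step 13
Reactants: 19 1,3-bis(benzyloxy)-5-bromo-2-methoxybenzene
Product: 21 3,5-bis(benzyloxy)-4-methoxybenzoic acid, via aryllithium 20 (not isolated)
Conditions: n-BuLi, THF, −78 °C; CO2; then aq HCl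
Reagents that add atoms: carbon dioxide, O=C=O
Why: Bromine–lithium exchange and carboxylation of the aryllithium with CO2.

Step 14
Reactants: 15 [(2S,3S)-2-[3,4-bis(benzyloxy)phenyl]-4,6-bis[(4-methylbenzyl)oxy]-2,3-dihydro-1-benzofuran-3-yl]methanol; 21 3,5-bis(benzyloxy)-4-methoxybenzoic acid
Product: 24 (2R,3R)-2-[3,4-bis(benzyloxy)phenyl]-5,7-bis[(4-methylbenzyl)oxy]-3,4-dihydro-2H-chromen-3-yl 3,5-bis(benzyloxy)-4-methoxybenzoate, via oxyphosphonium salt 22 (not isolated), via phenonium ion 23 (not isolated)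
Conditions: 21 (1.3 equiv), PPh3, DIAD, toluene, −20 to 25 °C
Reagents that add atoms: none
Why: Proposed new method: the Mitsunobu oxyphosphonium 22 of this primary alcohol, whose β-carbon carries the 2,4,6-trioxygenated ring A, should ionise with aryl participation faster than it is displaced directly, giving phenonium ion 23 (the ring-A ipso carbon bridging C3 and the old CH2); its only counter-ion, the carboxylate of 21, should then open the cyclopropane at the secondary ring-fusion carbon anti to the migrating aryl, which breaks the C3–aryl bond, turns the furan ring into pyran ring C (a stepwise, ionic 1,2-aryl shift with ring expansion) and puts the ester on C3 with inversion, so cis-(2S,3S)-15 gives the 2,3-cis (2R,3R) ester with C2 untouched; the closest known chemistry is the solvolytic 1,2-aryl shift of β-aryl sulfonates through phenonium ions (stereospecific, opening at the more substituted carbon) combined with ordinary Mitsunobu esterification.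

Step 15
Reactants: 24 (2R,3R)-2-[3,4-bis(benzyloxy)phenyl]-5,7-bis[(4-methylbenzyl)oxy]-3,4-dihydro-2H-chromen-3-yl 3,5-bis(benzyloxy)-4-methoxybenzoate
Product: 25 epicatechin 3-O-(4-O-methylgallate), (2R,3R)-2-(3,4-dihydroxyphenyl)-5,7-dihydroxy-3,4-dihydro-2H-chromen-3-yl 3,5-dihydroxy-4-methoxybenzoate
Conditions: H2 (1 atm), Pd(OH)2/C, THF/MeOH, 25 °C
Reagents that add atoms: none
Why: Hydrogenolysis removes all six benzyl-type ethers in one operation; the cyclic C2–O bond, the ester and both stereocenters survive these conditions in benzylated catechin gallates.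

**Compound list**

1 | catechol | Oc1ccccc1O | starting material
2 | 1,2-bis(benzyloxy)benzene | c1ccc(COc2ccccc2OCc2ccccc2)cc1 | intermediate
3 | 4-bromo-1,2-bis(benzyloxy)benzene | Brc1ccc(OCc2ccccc2)c(OCc2ccccc2)c1 | intermediate
4 | acrolein | C=CC=O | starting material
5 | [3,4-bis(benzyloxy)phenyl]lithium | [Li]c1ccc(OCc2ccccc2)c(OCc2ccccc2)c1 | intermediate (not isolated)
6 | rac-1-[3,4-bis(benzyloxy)phenyl]prop-2-en-1-ol | C=CC(O)c1ccc(OCc2ccccc2)c(OCc2ccccc2)c1 | intermediate
7 | (S)-[3,4-bis(benzyloxy)phenyl][(2R)-oxiran-2-yl]methanol (erythro) | O[C@@H](c1ccc(OCc2ccccc2)c(OCc2ccccc2)c1)[C@H]1CO1 | intermediate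
8 | resorcinol | Oc1cccc(O)c1 | starting material
9 | 1,3-bis[(4-methylbenzyl)oxy]benzene | Cc1ccc(COc2cccc(OCc3ccc(C)cc3)c2)cc1 | intermediate
10 | 2-{3,5-bis[(4-methylbenzyl)oxy]phenyl}-4,4,5,5-tetramethyl-1,3,2-dioxaborolane | Cc1ccc(COc2cc(OCc3ccc(C)cc3)cc(B3OC(C)(C)C(C)(C)O3)c2)cc1 | intermediate (not isolated)
11 | 3,5-bis[(4-methylbenzyl)oxy]phenol | Cc1ccc(COc2cc(O)cc(OCc3ccc(C)cc3)c2)cc1 | intermediate
12 | 2-bromo-3,5-bis[(4-methylbenzyl)oxy]phenol | Cc1ccc(COc2cc(O)c(Br)c(OCc3ccc(C)cc3)c2)cc1 | intermediate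
13 | (2R)-2-[(R)-[3,4-bis(benzyloxy)phenyl]{2-bromo-3,5-bis[(4-methylbenzyl)oxy]phenoxy}methyl]oxirane (threo) | Cc1ccc(COc2cc(OCc3ccc(C)cc3)c(Br)c(O[C@H](c3ccc(OCc4ccccc4)c(OCc4ccccc4)c3)[C@H]3CO3)c2)cc1 | intermediate
14 | aryllithium from 13 (Li in place of Br, same configuration) | Cc1ccc(COc2cc(OCc3ccc(C)cc3)c([Li])c(O[C@H](c3ccc(OCc4ccccc4)c(OCc4ccccc4)c3)[C@H]3CO3)c2)cc1 | intermediate (not isolated)
15 | [(2S,3S)-2-[3,4-bis(benzyloxy)phenyl]-4,6-bis[(4-methylbenzyl)oxy]-2,3-dihydro-1-benzofuran-3-yl]methanol (2,3-cis) | OC[C@H]1[C@@H](c2ccc(OCc3ccccc3)c(OCc3ccccc3)c2)Oc2cc(OCc3ccc(C)cc3)cc(OCc3ccc(C)cc3)c21 | intermediate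
16 | 4-bromophenol | Oc1ccc(Br)cc1 | starting material
17 | 4-bromo-2,6-diiodophenol | Oc1c(I)cc(Br)cc1I | intermediate
18 | 5-bromo-1,3-diiodo-2-methoxybenzene | COc1c(I)cc(Br)cc1I | intermediate
19 | 1,3-bis(benzyloxy)-5-bromo-2-methoxybenzene | COc1c(OCc2ccccc2)cc(Br)cc1OCc1ccccc1 | intermediate
20 | [3,5-bis(benzyloxy)-4-methoxyphenyl]lithium | COc1c(OCc2ccccc2)cc([Li])cc1OCc1ccccc1 | intermediate (not isolated)
21 | 3,5-bis(benzyloxy)-4-methoxybenzoic acid | COc1c(OCc2ccccc2)cc(C(=O)O)cc1OCc1ccccc1 | intermediate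
22 | {[(2S,3S)-2-[3,4-bis(benzyloxy)phenyl]-4,6-bis[(4-methylbenzyl)oxy]-2,3-dihydro-1-benzofuran-3-yl]methoxy}(triphenyl)phosphonium, carboxylate of 21 as counter-ion (cation drawn) | c1ccc([P+](OC[C@H]2[C@@H](c3ccc(OCc4ccccc4)c(OCc4ccccc4)c3)Oc3cc(OCc4ccc(C)cc4)cc(OCc4ccc(C)cc4)c32)(c2ccccc2)c2ccccc2)cc1 | intermediate (not isolated)
23 | phenonium ion: ring-A ipso carbon bridges C3 and the former CH2 as a cis-fused cyclopropane, charge spread over the trioxygenated ring, aryl-bearing carbon 2S, carboxylate of 21 as counter-ion (cation drawn, one resonance form) | O1C2=CC(=[O+]Cc3ccc(C)cc3)C=C(OCc3ccc(C)cc3)[C@@]24C[C@H]4[C@H]1c1ccc(OCc3ccccc3)c(OCc3ccccc3)c1 | intermediate (not isolated)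
24 | (2R,3R)-2-[3,4-bis(benzyloxy)phenyl]-5,7-bis[(4-methylbenzyl)oxy]-3,4-dihydro-2H-chromen-3-yl 3,5-bis(benzyloxy)-4-methoxybenzoate | COc1c(OCc2ccccc2)cc(C(=O)O[C@@H]2Cc3c(OCc4ccc(C)cc4)cc(OCc4ccc(C)cc4)cc3O[C@@H]2c2ccc(OCc3ccccc3)c(OCc3ccccc3)c2)cc1OCc1ccccc1 | intermediate
25 | epicatechin 3-O-(4-O-methylgallate), (2R,3R) | COc1c(O)cc(C(=O)O[C@@H]2Cc3c(O)cc(O)cc3O[C@@H]2c2ccc(O)c(O)c2)cc1O | target

**Step count and risks**

Total step count: 15.
Longest linear sequence: 8 steps (1, 2, 3, 4, 8, 9, 14, 15).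

The three steps most likely to fail:

Step 14 (the proposed new reaction). The carboxylate may collapse on the primary carbon of 23 and give the unrearranged primary ester, or be displaced directly before ionisation; a hydride shift is a lesser risk. The fallback uses known chemistry only, sets out from 13 and comes back to the route at 24. MgBr2·OEt2 (THF, 0 °C) opens the epoxide of 13 at its terminal carbon to give (1R,2S)-3-bromo-1-[3,4-bis(benzyloxy)phenyl]-1-{2-bromo-3,5-bis[(4-methylbenzyl)oxy]phenoxy}propan-2-ol F1 as its magnesium alkoxide. Bromine–lithium exchange on the aryl bromide (n-BuLi, −100 °C) and displacement of the primary bromide on warming (Parham cyclialkylation) close ring C directly and give (2R,3R)-2-[3,4-bis(benzyloxy)phenyl]-5,7-bis[(4-methylbenzyl)oxy]-3,4-dihydro-2H-chromen-3-ol F2. Esterification of F2 with 21 (EDC·HCl, DMAP, CH2Cl2) gives 24. This path has no ring expansion: the C3–O bond of the epoxide is kept throughout, so the same (2R,3R) configuration results.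

Step 9. The aryllithium may open the epoxide at the terminal carbon, or abstract the benzylic ether proton instead of cyclising. The fallback avoids organolithium chemistry; it sets out from 12 and from the alcohol that step 4 leaves unreacted when run with the D-tartrate instead, (R)-1-[3,4-bis(benzyloxy)phenyl]prop-2-en-1-ol F3, and comes back at 15. Mitsunobu coupling of 12 with F3 (PPh3, DIAD, inversion) gives 1-{[(1S)-1-[3,4-bis(benzyloxy)phenyl]prop-2-en-1-yl]oxy}-2-bromo-3,5-bis[(4-methylbenzyl)oxy]benzene F4. An intramolecular Heck reaction (Pd(OAc)2, PPh3, Ag2CO3, MeCN, 80 °C), which can only close exo, gives (2R)-2-[3,4-bis(benzyloxy)phenyl]-3-methylidene-4,6-bis[(4-methylbenzyl)oxy]-2,3-dihydro-1-benzofuran F5; the silver salt is there to suppress isomerisation to the benzofuran. Hydroboration with 9-BBN from the face opposite the C2 aryl group, then NaOH/H2O2, gives 15 with the 2,3-cis relationship.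

Step 12. The double C–O coupling next to the methoxy group may stop after one iodide or touch the bromide. The fallback replaces C–O coupling by borylation, oxidation and O-alkylation; it sets out from 18 and comes back at 19. Miyaura borylation of the two C–I bonds (PdCl2(dppf), B2pin2, KOAc, DMSO, 80 °C) gives 2,2'-(5-bromo-2-methoxy-1,3-phenylene)bis(4,4,5,5-tetramethyl-1,3,2-dioxaborolane) F6. Oxidation with NaOH/H2O2 gives 5-bromo-2-methoxybenzene-1,3-diol F7, and BnBr/K2CO3 gives 19.

**Further compounds**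

F1 | step 14 | (1R,2S)-3-bromo-1-[3,4-bis(benzyloxy)phenyl]-1-{2-bromo-3,5-bis[(4-methylbenzyl)oxy]phenoxy}propan-2-ol | Cc1ccc(COc2cc(OCc3ccc(C)cc3)c(Br)c(O[C@H](c3ccc(OCc4ccccc4)c(OCc4ccccc4)c3)[C@H](O)CBr)c2)cc1
F2 | step 14 | (2R,3R)-2-[3,4-bis(benzyloxy)phenyl]-5,7-bis[(4-methylbenzyl)oxy]-3,4-dihydro-2H-chromen-3-ol | O[C@@H]1Cc2c(OCc3ccc(C)cc3)cc(OCc3ccc(C)cc3)cc2O[C@@H]1c1ccc(OCc2ccccc2)c(OCc2ccccc2)c1
F3 | step 9 | (R)-1-[3,4-bis(benzyloxy)phenyl]prop-2-en-1-ol | C=C[C@@H](O)c1ccc(OCc2ccccc2)c(OCc2ccccc2)c1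
F4 | step 9 | 1-{[(1S)-1-[3,4-bis(benzyloxy)phenyl]prop-2-en-1-yl]oxy}-2-bromo-3,5-bis[(4-methylbenzyl)oxy]benzene | Cc1ccc(COc2cc(OCc3ccc(C)cc3)c(Br)c(O[C@H](c3ccc(OCc4ccccc4)c(OCc4ccccc4)c3)C=C)c2)cc1
F5 | step 9 | (2R)-2-[3,4-bis(benzyloxy)phenyl]-3-methylidene-4,6-bis[(4-methylbenzyl)oxy]-2,3-dihydro-1-benzofuran | C=C1[C@@H](c2ccc(OCc3ccccc3)c(OCc3ccccc3)c2)Oc2cc(OCc3ccc(C)cc3)cc(OCc3ccc(C)cc3)c21
F6 | step 12 | 2,2'-(5-bromo-2-methoxy-1,3-phenylene)bis(4,4,5,5-tetramethyl-1,3,2-dioxaborolane) | COc1c(B2OC(C)(C)C(C)(C)O2)cc(Br)cc1B1OC(C)(C)C(C)(C)O1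
F7 | step 12 | 5-bromo-2-methoxybenzene-1,3-diol | COc1c(O)cc(Br)cc1O
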